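Ring C is cut at two bonds, O1–C8a and C4a–C4, so that ring A arrives as 3,5-dimethoxybenzyne and everything else as an acyclic, enantiopure anti-aldol ester that already holds C2, C3 and ring B. In one operation the alkoxide oxygen adds to the aryne and the resulting aryl anion is acylated by the ester, closing the pyranone. The step exploits the fact that ring A carries O1 (at C8a) and the C4 carbonyl (at C4a) on adjacent carbons with the C5 methoxy next to C4a, the pattern a 3-methoxyaryne gives on nucleophile-then-electrophile addition. The precursor is the O-silylated methyl (2R,3R)-3-aryl-3-hydroxy-2-methoxypropanoate plus an o-silylaryl triflate.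

Key step: step 10

Assumption: in the open-transition-state anti glycolate aldol the TiCl4-bound aldehyde is taken to attack the thiocarbonyl-chelated Z enolate on the face away from the 4-benzyl group, so the (S)-auxiliary gives the (2R,3R) adduct; if the sense proves opposite, the (R)-auxiliary is used with nothing else changed.

Step 1
Reactants: 1 3,5-dimethoxyphenol
Product: 2 3,5-dimethoxyphenyl N-isopropylcarbamate
Conditions: i-PrNCO, Et3N (cat.), CH2Cl2, rt
Reagents that add atoms: isopropyl isocyanate, CC(C)N=C=O
Why: Base-catalysed addition of the phenol across the isocyanate (O-carbamoylation) should give a carbamate that is a strong ortho-directing group and can later be removed under mild basic conditions.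

Step 2
Reactants: 2 3,5-dimethoxyphenyl N-isopropylcarbamate
Product: 6 3,5-dimethoxy-2-(trimethylsilyl)phenyl N-isopropylcarbamate, via N-silyl carbamate 3 (not isolated), via aryllithium 4 (not isolated), via C-silylated N-silyl carbamate 5 (not isolated)
Conditions: TBSOTf, TMEDA, Et2O, 0 °C to rt; n-BuLi, TMEDA, −78 °C; TMSCl, −78 °C to rt; aq. NaHSO4
Reagents that add atoms: chlorotrimethylsilane, C[Si](C)(C)Cl
Why: Directed ortho-metalation, in which the N-silylated carbamate and the neighbouring methoxy group together should steer n-BuLi/TMEDA to C2 rather than to C4 between the two methoxy groups, followed by a TMSCl quench and an acidic work-up that hydrolyses only the N–Si bond.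

Step 3
Reactants: 6 3,5-dimethoxy-2-(trimethylsilyl)phenyl N-isopropylcarbamate
Product: 8 3,5-dimethoxy-2-(trimethylsilyl)phenyl trifluoromethanesulfonate, via silylphenol 7 (not isolated)
Conditions: Et2NH, DBU, MeCN, 40 °C; then PhNTf2, rt
Reagents that add atoms: N-phenylbis(trifluoromethanesulfonimide), O=S(=O)(N(c1ccccc1)S(=O)(=O)C(F)(F)F)C(F)(F)F
Why: DBU should trigger E1cB loss of isopropyl isocyanate from the N–H carbamate (trapped by Et2NH as a urea), and the freed phenoxide is O-sulfonylated by PhNTf2 in the same pot, which avoids isolating the protodesilylation-prone silylphenol.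

Step 4
Reactants: 9 methoxyhydroquinone (2-methoxybenzene-1,4-diol)
Product: 10 1,4-bis(benzyloxy)-2-methoxybenzene
Conditions: BnBr, K2CO3, DMF, 60 °C, degassed, Ar
Reagents that add atoms: benzyl bromide, BrCc1ccccc1
Why: Williamson ether synthesis on both phenoxides should proceed cleanly once air is excluded, so the hydroquinone is not oxidised to the quinone before alkylation.

Step 5
Reactants: 10 1,4-bis(benzyloxy)-2-methoxybenzene
Product: 12 2,5-bis(benzyloxy)-4-methoxybenzaldehyde, via aryl iminium chloride 11 (not isolated)
Conditions: POCl3, DMF, 0 to 70 °C; then H2O, 0 °C to rt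
Reagents that add atoms: N,N-dimethylformamide, CN(C)C=O; water, O
Why: Vilsmeier–Haack formylation should occur para to the methoxy group and ortho to a benzyloxy group, the most activated and least hindered site, as is usual for 1,2,4-trialkoxybenzenes, and benzyl ethers tolerate the reagent.

Step 6
Reactants: 13 methoxyacetyl chloride; 14 (S)-4-benzyl-1,3-oxazolidine-2-thione
Product: 15 (S)-4-benzyl-3-(methoxyacetyl)-1,3-oxazolidine-2-thione
Conditions: Et3N, CH2Cl2, 0 °C
Reagents that add atoms: none
Why: N-acylation of the oxazolidinethione nitrogen by the acid chloride under amine base should give the activated imide needed for soft enolisation.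

Step 7
Reactants: 15 (S)-4-benzyl-3-(methoxyacetyl)-1,3-oxazolidine-2-thione; 12 2,5-bis(benzyloxy)-4-methoxybenzaldehyde
Product: 17 (S)-4-benzyl-3-[(2R,3R)-3-[2,5-bis(benzyloxy)-4-methoxyphenyl]-3-hydroxy-2-methoxypropanoyl]-1,3-oxazolidine-2-thione, via trichlorotitanium enolate 16 (not isolated)
Conditions: TiCl4 (1.1 equiv), i-Pr2NEt (1.1 equiv), CH2Cl2, −78 °C; then 12 premixed with TiCl4, −78 °C; aq. NH4Cl at −78 °C
Reagents that add atoms: none
Why: Titanium-mediated anti-selective glycolate aldol of an N-acyloxazolidinethione, in which the aldehyde carrying its own TiCl4 should add through an open transition state to the thiocarbonyl-chelated Z enolate on the face away from the 4-benzyl group (setting the α-carbon as R) with anti topicity (setting the carbinol carbon as R).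

Step 8
Reactants: 17 (S)-4-benzyl-3-[(2R,3R)-3-[2,5-bis(benzyloxy)-4-methoxyphenyl]-3-hydroxy-2-methoxypropanoyl]-1,3-oxazolidine-2-thione
Product: 18 methyl (2R,3R)-3-[2,5-bis(benzyloxy)-4-methoxyphenyl]-3-hydroxy-2-methoxypropanoate
Conditions: imidazole, MeOH, rt
Reagents that add atoms: methanol, CO
Why: Imidazole-catalysed methanolysis (acyl transfer) of the activated N-acyl oxazolidinethione runs under nearly neutral conditions, so neither retro-aldol cleavage nor epimerisation of the α-carbon is expected and the auxiliary is released intact.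

Step 9
Reactants: 18 methyl (2R,3R)-3-[2,5-bis(benzyloxy)-4-methoxyphenyl]-3-hydroxy-2-methoxypropanoate
Product: 19 methyl (2R,3R)-3-[2,5-bis(benzyloxy)-4-methoxyphenyl]-2-methoxy-3-(trimethylsilyloxy)propanoate
Conditions: TMSCl, Et3N, DMAP (cat.), Et2O, 0 °C to rt; filter, evaporate, use crude
Reagents that add atoms: chlorotrimethylsilane, C[Si](C)(C)Cl
Why: Routine O-silylation of the secondary alcohol removes the only acidic proton, so that fluoride in the next step should release the alkoxide and the aryne together in a medium free of O–H.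

Step 10
Reactants: 19 methyl (2R,3R)-3-[2,5-bis(benzyloxy)-4-methoxyphenyl]-2-methoxy-3-(trimethylsilyloxy)propanoate; 8 3,5-dimethoxy-2-(trimethylsilyl)phenyl trifluoromethanesulfonate
Product: 23 (2R,3R)-2-[2,5-bis(benzyloxy)-4-methoxyphenyl]-3,5,7-trimethoxychroman-4-one, via 3,5-dimethoxybenzyne 20 (not isolated), via caesium alkoxide 21 (not isolated), via aryl anion 22 (not isolated)
Conditions: 8 (1.5 equiv), CsF (4 equiv), 18-crown-6 (0.5 equiv), THF, 0 °C to rt, short contact time; pH 7 phosphate buffer at 0 °C
Reagents that add atoms: none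
Why: Proposed new method: fluoride removes the O-silyl group of 19 and the C-silyl group of 8 in a medium without O–H protons, so alkoxide 21 and benzyne 20 arise together; the alkoxide adds to the aryne carbon remote from the flanking methoxy group (the future C8a), which places aryl anion 22 on the carbon next to that methoxy (the future C4a), where induction and the distortion of the aryne both favour it. The anion then attacks the ester carbonyl and loss of methoxide from the tetrahedral intermediate gives the ketone, closing ring C in a 6-exo-trig mode. The closest known reaction type is the fluoride-triggered union of o-silylaryl triflates with methyl salicylates to give xanthones (O-arylation followed by intramolecular acyl capture), supported by aryne acyl-alkylation and Parham-type cycloacylation; an aliphatic β-silyloxy ester has not been used in this way. No stereocentre is created and no bond to C2 or C3 is made or broken, so the anti (2R,3R) pair from step 7 should become the 2,3-trans pair of the chromanone, which is also the more stable arrangement at the enolisable C3. The step needs regioselective O-addition, secured by the methoxy group beside the aryne bond, and acyl capture in preference to proton quench, secured by the silyl mask on oxygen and the six-membered intramolecular trap; low temperature and a buffered quench are meant to limit retro-aldol cleavage and base-induced opening of ring C.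

Step 11
Reactants: 23 (2R,3R)-2-[2,5-bis(benzyloxy)-4-methoxyphenyl]-3,5,7-trimethoxychroman-4-one
Product: 24 (2R,3R)-2-(2,5-dihydroxy-4-methoxyphenyl)-3,5,7-trimethoxychroman-4-one (CNP0281794.1)
Conditions: H2 (1 atm), Pd/C, EtOAc, rt; filtration and isolation under Ar
Reagents that add atoms: none
Why: Catalytic hydrogenolysis of the two aryl benzyl ethers in a neutral aprotic solvent should leave the aryl methyl ethers, the ketone and both stereocentres untouched, and inert handling protects the hydroquinone from oxidation to the quinone.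

Compound list
1 | 3,5-dimethoxyphenol | COc1cc(O)cc(OC)c1 | starting material
2 | 3,5-dimethoxyphenyl N-isopropylcarbamate | COc1cc(OC(=O)NC(C)C)cc(OC)c1 | intermediate
3 | 3,5-dimethoxyphenyl N-(tert-butyldimethylsilyl)-N-isopropylcarbamate | COc1cc(OC(=O)N(C(C)C)[Si](C)(C)C(C)(C)C)cc(OC)c1 | intermediate
4 | 2-lithio-3,5-dimethoxyphenyl N-(tert-butyldimethylsilyl)-N-isopropylcarbamate | COc1cc(OC)c([Li])c(OC(=O)N(C(C)C)[Si](C)(C)C(C)(C)C)c1 | intermediate
5 | 3,5-dimethoxy-2-(trimethylsilyl)phenyl N-(tert-butyldimethylsilyl)-N-isopropylcarbamate | COc1cc(OC)c([Si](C)(C)C)c(OC(=O)N(C(C)C)[Si](C)(C)C(C)(C)C)c1 | intermediate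
6 | 3,5-dimethoxy-2-(trimethylsilyl)phenyl N-isopropylcarbamate | COc1cc(OC)c([Si](C)(C)C)c(OC(=O)NC(C)C)c1 | intermediate
7 | 3,5-dimethoxy-2-(trimethylsilyl)phenol (present as its DBU-H phenoxide) | COc1cc(OC)c([Si](C)(C)C)c(O)c1 | intermediate
8 | 3,5-dimethoxy-2-(trimethylsilyl)phenyl trifluoromethanesulfonate | COc1cc(OC)c([Si](C)(C)C)c(OS(=O)(=O)C(F)(F)F)c1 | intermediate
9 | methoxyhydroquinone (2-methoxybenzene-1,4-diol) | COc1cc(O)ccc1O | starting material
10 | 1,4-bis(benzyloxy)-2-methoxybenzene | COc1cc(OCc2ccccc2)ccc1OCc1ccccc1 | intermediate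
11 | N-[2,5-bis(benzyloxy)-4-methoxybenzylidene]-N-methylmethanaminium chloride | COc1cc(OCc2ccccc2)c(C=[N+](C)C)cc1OCc1ccccc1.[Cl-] | intermediate
12 | 2,5-bis(benzyloxy)-4-methoxybenzaldehyde | COc1cc(OCc2ccccc2)c(C=O)cc1OCc1ccccc1 | intermediate
13 | methoxyacetyl chloride | COCC(=O)Cl | starting material
14 | (S)-4-benzyl-1,3-oxazolidine-2-thione | S=C1OC[C@H](Cc2ccccc2)N1 | starting material
15 | (S)-4-benzyl-3-(methoxyacetyl)-1,3-oxazolidine-2-thione | COCC(=O)N1C(=S)OC[C@@H]1Cc1ccccc1 | intermediate
16 | Z trichlorotitanium enolate of 15 | CO/C=C(\O[Ti](Cl)(Cl)Cl)N1C(=S)OC[C@@H]1Cc1ccccc1 | intermediate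
17 | (S)-4-benzyl-3-[(2R,3R)-3-[2,5-bis(benzyloxy)-4-methoxyphenyl]-3-hydroxy-2-methoxypropanoyl]-1,3-oxazolidine-2-thione | O[C@H](c1cc(OCc2ccccc2)c(OC)cc1OCc1ccccc1)[C@@H](OC)C(=O)N1C(=S)OC[C@@H]1Cc1ccccc1 | intermediate
18 | methyl (2R,3R)-3-[2,5-bis(benzyloxy)-4-methoxyphenyl]-3-hydroxy-2-methoxypropanoate | O[C@H](c1cc(OCc2ccccc2)c(OC)cc1OCc1ccccc1)[C@@H](OC)C(=O)OC | intermediate
19 | methyl (2R,3R)-3-[2,5-bis(benzyloxy)-4-methoxyphenyl]-2-methoxy-3-(trimethylsilyloxy)propanoate | C[Si](C)(C)O[C@H](c1cc(OCc2ccccc2)c(OC)cc1OCc1ccccc1)[C@@H](OC)C(=O)OC | intermediate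
20 | 3,5-dimethoxybenzyne (1,2-didehydro-3,5-dimethoxybenzene) | COC1=CC(OC)=CC#C1 | intermediate
21 | caesium alkoxide of 18 | [Cs+].[O-][C@H](c1cc(OCc2ccccc2)c(OC)cc1OCc1ccccc1)[C@@H](OC)C(=O)OC | intermediate
22 | caesium aryl anion of the 3,5-dimethoxyphenyl ether of 18 (carbanion at the ring carbon between the ether oxygen and a methoxy group) | COc1cc(OC)[c-]c(O[C@H](c2cc(OCc3ccccc3)c(OC)cc2OCc2ccccc2)[C@@H](OC)C(=O)OC)c1.[Cs+] | intermediate
23 | (2R,3R)-2-[2,5-bis(benzyloxy)-4-methoxyphenyl]-3,5,7-trimethoxychroman-4-one | COc1cc(OC)c2c(c1)O[C@H](c1cc(OCc3ccccc3)c(OC)cc1OCc1ccccc1)[C@@H](OC)C2=O | intermediate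
24 | (2R,3R)-2-(2,5-dihydroxy-4-methoxyphenyl)-3,5,7-trimethoxychroman-4-one (CNP0281794.1), 2,3-trans | COc1cc(OC)c2c(c1)O[C@H](c1cc(O)c(OC)cc1O)[C@@H](OC)C2=O | target

Total step count: 11 (steps 1–3 to the aryne precursor, steps 4–5 to the aldehyde, step 6 to the acylated auxiliary, steps 7–11 from the aldol to the target).
Longest linear sequence: 7 steps (steps 4, 5, 7, 8, 9, 10, 11, from methoxyhydroquinone 9).

Steps most likely to fail

1. Step 10. The aryl anion may be quenched by a proton before it reaches the ester, so that only O-arylation occurs. The transient alkoxide may undergo retro-aldol cleavage or β-elimination. The expelled methoxide may open or epimerise ring C. The fallback uses known chemistry and closes ring C by ketone synthesis followed by intramolecular SNAr. It sets out from aldol adduct 17. Transamidation with MeNHOMe·HCl and imidazole in CH2Cl2 gives the Weinreb amide (2R,3R)-3-[2,5-bis(benzyloxy)-4-methoxyphenyl]-3-hydroxy-N,2-dimethoxy-N-methylpropanamide F1. TESCl and imidazole convert it into the triethylsilyl ether F2. Addition of 2-fluoro-4,6-dimethoxyphenyllithium (from 2-bromo-1-fluoro-3,5-dimethoxybenzene and n-BuLi at −78 °C) gives (2R,3R)-3-[2,5-bis(benzyloxy)-4-methoxyphenyl]-1-(2-fluoro-4,6-dimethoxyphenyl)-2-methoxy-3-(triethylsilyloxy)propan-1-one F3. TBAF buffered with AcOH removes the silyl group to give the hydroxy ketone F4. With K2CO3 in DMF its alkoxide displaces the fluoride ortho to the ketone. This forms the O1–C8a bond without touching C2 or C3, and the sequence rejoins the route at chromanone 23.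

2. Step 7. Chelation of TiCl4 by the ortho-benzyloxy aldehyde may erode anti selectivity or facial control. The electron-rich benzylic titanium alkoxide may ionise and scramble the carbinol centre. The Lewis acid may also remove the ortho benzyl ether. The fallback replaces auxiliary control by reagent control and sets out from aldehyde 12. An asymmetric Mukaiyama aldol with (Z)-1-(ethylthio)-2-methoxy-1-(trimethylsilyloxy)ethene is promoted by Sn(OTf)2 (divalent tin), a chiral 2-(aminomethyl)pyrrolidine diamine and Bu2Sn(OAc)2 in CH2Cl2 at −78 °C. This system is established for anti-α-alkoxy-β-hydroxy thioesters, and the diamine enantiomer is chosen to deliver the (2R,3R) series. After aqueous acidic work-up it should give S-ethyl (2R,3R)-3-[2,5-bis(benzyloxy)-4-methoxyphenyl]-3-hydroxy-2-methoxypropanethioate F5. Mild methanolysis (K2CO3, MeOH, 0 °C) converts F5 into methyl ester 18, where the route is rejoined.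

3. Step 11. Over-reduction may occur, either by hydrogenolysis of the doubly activated benzylic C2–O1 bond or by reduction of the C4 ketone. The hydroquinone may also oxidise in air during isolation. The fallback is a non-reductive cleavage that sets out from 23. BCl3 with pentamethylbenzene as cation scavenger in CH2Cl2 at −78 °C, quenched cold so that the chelated C5 methyl ether is not attacked, should remove both benzyl groups and lead directly to target 24. It makes no new compound (F0).

Further compounds
F1 | step 10 | (2R,3R)-3-[2,5-bis(benzyloxy)-4-methoxyphenyl]-3-hydroxy-N,2-dimethoxy-N-methylpropanamide | O[C@H](c1cc(OCc2ccccc2)c(OC)cc1OCc1ccccc1)[C@@H](OC)C(=O)N(C)OC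
F2 | step 10 | (2R,3R)-3-[2,5-bis(benzyloxy)-4-methoxyphenyl]-N,2-dimethoxy-N-methyl-3-(triethylsilyloxy)propanamide | CC[Si](CC)(CC)O[C@H](c1cc(OCc2ccccc2)c(OC)cc1OCc1ccccc1)[C@@H](OC)C(=O)N(C)OC
F3 | step 10 | (2R,3R)-3-[2,5-bis(benzyloxy)-4-methoxyphenyl]-1-(2-fluoro-4,6-dimethoxyphenyl)-2-methoxy-3-(triethylsilyloxy)propan-1-one | CC[Si](CC)(CC)O[C@H](c1cc(OCc2ccccc2)c(OC)cc1OCc1ccccc1)[C@@H](OC)C(=O)c1c(F)cc(OC)cc1OC
F4 | step 10 | (2R,3R)-3-[2,5-bis(benzyloxy)-4-methoxyphenyl]-1-(2-fluoro-4,6-dimethoxyphenyl)-3-hydroxy-2-methoxypropan-1-one | O[C@H](c1cc(OCc2ccccc2)c(OC)cc1OCc1ccccc1)[C@@H](OC)C(=O)c1c(F)cc(OC)cc1OC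
F5 | step 7 | S-ethyl (2R,3R)-3-[2,5-bis(benzyloxy)-4-methoxyphenyl]-3-hydroxy-2-methoxypropanethioate | O[C@H](c1cc(OCc2ccccc2)c(OC)cc1OCc1ccccc1)[C@@H](OC)C(=O)SCC
F0 | step 11 | none | none
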